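**Retrosynthetic overview**

- The strategy rests on the vicinal pair C6/C7 of the γ-lactone ring (O–C6–C7–C11–C12): C6 carries the lactone oxygen and alkenyl C5, C7 carries the acrylate carbon C11. Both are set by anti addition of a Z-dienyl group (to C6) and an acrylate carbon (to C7) across the C6=C7 bond of an E-alkenylboronate.
- Disconnections, backwards: C8–O acyl bond; C2=C3 by ring-closing metathesis (ten-membered carbocycle C1–C10); lactone C12–O after oxidation of C6–B; C5–C6 and C7–C11 in one three-component conjunctive coupling (dienyllithium, alkenylboronate, methyl 2-bromoacrylate).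
- Fragments: alkenylboronate from (S)-glycidol (C8) with the C1–C10 oxirane from a Sharpless epoxidation; Z-iododiene from propargyl alcohol; epoxy acid from tiglyl alcohol.
- Ring order: C1–C10 oxirane (before the coupling), γ-lactone, ten-membered ring; the side-chain oxirane arrives with the acid.

Key step: step 16

Assumption: germacrane numbering is used throughout (C1/C10 oxirane, C2=C3, C4(Me)=C5, C6 lactone O–CH, C7, C8 acyloxy CH, C11=C13, C12 carbonyl); the acyl group read from the SMILES is the cis-dimethyl (epoxytiglate) isomer, (2S,3R)-2,3-dimethyloxirane-2-carboxylate. The boron ligand is changed from pinacol to the cis-1,2-dimethylacenaphthylene-1,2-diol ("mac") ester, because β-substituted alkenyl pinacol boronates tend to undergo direct Suzuki transfer instead of the metallate shift.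

**Step 1**
Reactants: 1 (S)-glycidol
Product: 2 (R)-2-{[(4-methoxybenzyl)oxy]methyl}oxirane
Conditions: NaH, PMBCl, Bu4NI (cat.), THF/DMF, 0 °C to rt
Reagents that add atoms: 4-methoxybenzyl chloride, COc1ccc(CCl)cc1
Why: Williamson etherification of the primary alkoxide leaves the stereocentre untouched (the degenerate Payne shift of glycidol returns the same enantiomer), and the label changes from S to R only through CIP priority.

**Step 2**
Reactants: 2 (R)-2-{[(4-methoxybenzyl)oxy]methyl}oxirane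
Product: 3 (R)-1-[(4-methoxybenzyl)oxy]pent-4-yn-2-ol
Conditions: LiC≡CH·H2NCH2CH2NH2, DMSO, 0 °C to rt
Reagents that add atoms: lithium acetylide–ethylenediamine complex, [Li]C#C.NCCN
Why: SN2 opening of the terminal epoxide at its CH2 carbon by acetylide does not break the C–O bond at the stereocentre (future C8).

**Step 3**
Reactants: 3 (R)-1-[(4-methoxybenzyl)oxy]pent-4-yn-2-ol
Product: 4 (R)-tert-butyl({1-[(4-methoxybenzyl)oxy]pent-4-yn-2-yl}oxy)dimethylsilane
Conditions: TBSCl, imidazole, DMF, rt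
Reagents that add atoms: tert-butyldimethylsilyl chloride, CC(C)(C)[Si](C)(C)Cl
Why: standard silylation of the secondary alcohol gives an ether that survives organoaluminium, oxidation, organolithium and palladium steps.

**Step 4**
Reactants: 4 (R)-tert-butyl({1-[(4-methoxybenzyl)oxy]pent-4-yn-2-yl}oxy)dimethylsilane
Product: 7 (2E,5R)-5-[(tert-butyldimethylsilyl)oxy]-6-[(4-methoxybenzyl)oxy]-3-methylhex-2-en-1-ol, via alkenyldimethylalane 5 (not isolated), via lithium alkenylalanate 6 (not isolated)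
Conditions: Me3Al, Cp2ZrCl2 (cat.), CH2Cl2, 0 °C to rt; n-BuLi, THF, −78 °C; (CH2O)n, rt
Reagents that add atoms: trimethylaluminium, C[Al](C)C; paraformaldehyde, C=O
Why: Zr-catalysed syn carboalumination of the terminal alkyne (Negishi) places methyl on the internal and aluminium on the terminal carbon, and the derived alanate is hydroxymethylated with retention to give the E-trisubstituted allylic alcohol.

**Step 5**
Reactants: 7 (2E,5R)-5-[(tert-butyldimethylsilyl)oxy]-6-[(4-methoxybenzyl)oxy]-3-methylhex-2-en-1-ol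
Product: 8 {(2R,3R)-3-[(2R)-2-[(tert-butyldimethylsilyl)oxy]-3-[(4-methoxybenzyl)oxy]propyl]-3-methyloxiran-2-yl}methanol
Conditions: Ti(OiPr)4 (cat.), D-(−)-diethyl tartrate, t-BuOOH, 4 Å MS, CH2Cl2, −20 °C
Reagents that add atoms: tert-butyl hydroperoxide, CC(C)(C)OO
Why: Sharpless asymmetric epoxidation with the D-(−)-tartrate catalyst adds oxygen syn to one face of the E-allylic alcohol and sets C1 and C10 (both R) under reagent control, independent of the remote C8 centre.

**Step 6**
Reactants: 8 {(2R,3R)-3-[(2R)-2-[(tert-butyldimethylsilyl)oxy]-3-[(4-methoxybenzyl)oxy]propyl]-3-methyloxiran-2-yl}methanol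
Product: 9 (2S,3R)-3-[(2R)-2-[(tert-butyldimethylsilyl)oxy]-3-[(4-methoxybenzyl)oxy]propyl]-3-methyloxirane-2-carbaldehyde
Conditions: Dess–Martin periodinane, NaHCO3, CH2Cl2, 0 °C to rt
Reagents that add atoms: none
Why: buffered Dess–Martin oxidation gives the α,β-epoxy aldehyde without opening the oxirane or epimerising C1 (the 2S label is a CIP change only).

**Step 7**
Reactants: 9 (2S,3R)-3-[(2R)-2-[(tert-butyldimethylsilyl)oxy]-3-[(4-methoxybenzyl)oxy]propyl]-3-methyloxirane-2-carbaldehyde
Product: 10 (2R,3R)-2-[(2R)-2-[(tert-butyldimethylsilyl)oxy]-3-[(4-methoxybenzyl)oxy]propyl]-2-methyl-3-vinyloxirane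
Conditions: Ph3PCH3Br, KHMDS, THF, −78 to 0 °C
Reagents that add atoms: methyltriphenylphosphonium bromide, C[P+](c1ccccc1)(c1ccccc1)c1ccccc1.[Br-]
Why: Wittig methylenation with the salt-free ylide turns the epoxy aldehyde into the vinyl oxirane without touching the oxirane carbons.

**Step 8**
Reactants: 10 (2R,3R)-2-[(2R)-2-[(tert-butyldimethylsilyl)oxy]-3-[(4-methoxybenzyl)oxy]propyl]-2-methyl-3-vinyloxirane
Product: 11 (2R)-2-[(tert-butyldimethylsilyl)oxy]-3-[(2R,3R)-2-methyl-3-vinyloxiran-2-yl]propan-1-ol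
Conditions: DDQ, CH2Cl2/pH 7 buffer, 0 °C
Reagents that add atoms: none
Why: oxidative PMB cleavage (benzylic hydride abstraction, then hydrolysis of the oxocarbenium ion) leaves the TBS ether and the vinyl oxirane intact.

**Step 9**
Reactants: 11 (2R)-2-[(tert-butyldimethylsilyl)oxy]-3-[(2R,3R)-2-methyl-3-vinyloxiran-2-yl]propan-1-ol
Product: 12 (2R)-2-[(tert-butyldimethylsilyl)oxy]-3-[(2R,3R)-2-methyl-3-vinyloxiran-2-yl]propanal
Conditions: Dess–Martin periodinane, NaHCO3, CH2Cl2, 0 °C to rt
Reagents that add atoms: none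
Why: Dess–Martin oxidation gives the α-silyloxy aldehyde, which is used crude to avoid epimerisation at C8.

**Step 10**
Reactants: 12 (2R)-2-[(tert-butyldimethylsilyl)oxy]-3-[(2R,3R)-2-methyl-3-vinyloxiran-2-yl]propanal
Product: 13 2-{(1E,3R)-3-[(tert-butyldimethylsilyl)oxy]-4-[(2R,3R)-2-methyl-3-vinyloxiran-2-yl]but-1-en-1-yl}-4,4,5,5-tetramethyl-1,3,2-dioxaborolane
Conditions: CH2(Bpin)2, LiTMP, THF, 0 °C; then 12, −78 °C to rt
Reagents that add atoms: bis(pinacolatoboryl)methane, CC1(C)OB(CB2OC(C)(C)C(C)(C)O2)OC1(C)C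
Why: boron–Wittig olefination, in which the α,α-diboryl carbanion adds to the aldehyde and syn B–O elimination gives the E-alkenylboronate.

**Step 11**
Reactants: 14 acenaphthenequinone
Product: 15 (1R,2S)-1,2-dimethyl-1,2-dihydroacenaphthylene-1,2-diol (cis, meso; "mac" diol)
Conditions: Me3Al, PhMe, 0 °C to rt; recrystallisation
Reagents that add atoms: trimethylaluminium, C[Al](C)C
Why: twofold 1,2-addition of methyl to the diketone, the second directed by the aluminium alkoxide, should favour the cis diol, which is the isomer able to bridge boron.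

**Step 12**
Reactants: 13 the pinacol alkenylboronate; 15 mac diol
Product: 17 B(mac) ester of {(1E,3R)-3-[(tert-butyldimethylsilyl)oxy]-4-[(2R,3R)-2-methyl-3-vinyloxiran-2-yl]but-1-en-1-yl}boronic acid, via alkenylboronic acid 16 (not isolated)
Conditions: NaIO4, NH4OAc, acetone/H2O, rt; then 15, MgSO4, CH2Cl2, rt
Reagents that add atoms: none
Why: periodate cleaves the pinacol and frees the boronic acid, which condenses with the cis diol to the hindered B(mac) ester needed in step 16.

**Step 13**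
Reactants: 18 propargyl alcohol
Product: 20 (Z)-3-iodo-2-methylprop-2-en-1-ol, via cyclic alkenylmagnesium alkoxide 19 (not isolated)
Conditions: MeMgBr, CuI (cat.), THF, −10 °C to rt; then I2, −78 to 0 °C
Reagents that add atoms: methylmagnesium bromide, C[Mg]Br; iodine, II
Why: copper-catalysed anti carbomagnesiation of the propargylic alkoxide gives the five-membered magnesium chelate, and iodinolysis with retention places iodine cis to CH2OH.

**Step 14**
Reactants: 20 (Z)-3-iodo-2-methylprop-2-en-1-ol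
Product: 21 (Z)-3-iodo-2-methylprop-2-enal
Conditions: MnO2, CH2Cl2, rt, dark
Reagents that add atoms: none
Why: MnO2 oxidises the allylic alcohol under neutral conditions, which keeps the Z geometry of the β-iodoenal.

**Step 15**
Reactants: 21 (Z)-3-iodo-2-methylprop-2-enal
Product: 22 (Z)-1-iodo-2-methylbuta-1,3-diene
Conditions: Ph3PCH3Br, KHMDS, THF, −78 to 0 °C; kept as a pentane/Et2O solution
Reagents that add atoms: methyltriphenylphosphonium bromide, C[P+](c1ccccc1)(c1ccccc1)c1ccccc1.[Br-]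
Why: Wittig methylenation of the aldehyde does not involve the C=C(I) bond, so the Z geometry is retained.

**Step 16**
Reactants: 22 (Z)-1-iodo-2-methylbuta-1,3-diene; 17 the alkenyl B(mac) ester; 23 methyl 2-bromoacrylate
Product: 26 methyl (3R,4R,5Z)-3-{(1R)-1-[(tert-butyldimethylsilyl)oxy]-2-[(2R,3R)-2-methyl-3-vinyloxiran-2-yl]ethyl}-6-methyl-2-methylidene-4-[B(mac)]octa-5,7-dienoate (C6 boronate with C7 acrylate), via dienyllithium 24 (not isolated), via boron ate complex 25 (not isolated)
Conditions: 22, t-BuLi (2 equiv), Et2O, −78 °C; 17, THF, −78 °C to rt; then Pd(OAc)2 (3 mol %), MandyPhos (3.6 mol %, antipode for Si-face palladation of C7), NaOTf, 23, THF/DMSO, 40 °C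
Reagents that add atoms: none
Why: Iodine–lithium exchange gives 24 with retention of the Z geometry, 24 adds to boron of 17 to give ate complex 25, the alkenyl–Pd(II) formed from 23 (halide taken up by NaOTf) binds the C6=C7 bond and induces 1,2-migration of the dienyl group from boron to C6 anti to palladium, and reductive elimination at C7 with retention forms C7–C11. The closest known reaction type is the Pd/MandyPhos conjunctive cross-coupling of alkenylboron ate complexes, which is established for β-substituted alkenyl B(mac) acceptors, for alkenyl migrating groups and for alkenyl halide electrophiles with a triflate additive. No ring is closed; the bonds C5–C6 and C7–C11 are formed. The C6/C7 relationship (6R,7R, that of the trans lactone) follows from stereospecific anti addition across the E olefin, and the absolute sense (C5 to the Si face of C6, palladium and C11 to the Si face of C7) is controlled by the diphosphine and reinforced by the C8 silyl ether, since this is the face anti to the allylic C–O bond with H8 eclipsing the olefin. The step needs metallate shift instead of direct Suzuki transfer, which the hindered mac ligand secures, and it needs C6=C7 and not the dienyl group to act as acceptor, which the trisubstituted, more hindered C4=C5 bond secures. It also needs oxidative addition to 23 to outrun ionisation of the vinyl oxirane by Pd(0), for which the activated bromoacrylate is kept in excess over a low catalyst loading.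

**Step 17**
Reactants: 26 the C6 boronate
Product: 28 (4S,5R)-4-{(1R)-1-[(tert-butyldimethylsilyl)oxy]-2-[(2R,3R)-2-methyl-3-vinyloxiran-2-yl]ethyl}-3-methylidene-5-[(1Z)-2-methylbuta-1,3-dien-1-yl]oxolan-2-one, via hydroxy ester 27 (not isolated)
Conditions: NaBO3·4H2O, THF/H2O, 0 °C to rt; then PPTS (cat.), CH2Cl2, rt
Reagents that add atoms: sodium perborate, B(=O)O[O-].[Na+]
Why: peroxide oxidation of the C6–B bond proceeds with retention (1,2-shift of C6 from boron to oxygen), and acid-catalysed attack of the C6 hydroxyl on the methyl ester closes the trans-disubstituted α-methylene γ-lactone (the 4S label is a CIP effect of the silyl ether).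

**Step 18**
Reactants: 28 the bis-vinyl lactone
Product: 29 (1R,2Z,4Z,6R,7S,8R,10R)-8-[(tert-butyldimethylsilyl)oxy]-1,10-epoxygermacra-2,4,11(13)-trien-12,6-olide (target skeleton with OTBS at C8)
Conditions: Grubbs II (15 mol %), 1,4-benzoquinone (cat.), PhMe (1 mM), 80 °C
Reagents that add atoms: none
Why: ring-closing metathesis of the two monosubstituted vinyl groups (the methylene lactone and the trisubstituted C4=C5 bond are poor partners) closes the ten-membered ring, in which the flanking Z olefin and trans oxirane should allow only the Z C2=C3 bond.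

**Step 19**
Reactants: 29 the macrocyclic silyl ether
Product: 30 (1R,2Z,4Z,6R,7R,8R,10R)-1,10-epoxy-8-hydroxygermacra-2,4,11(13)-trien-12,6-olide
Conditions: TBAF, AcOH (1:1), THF, 0 °C to rt
Reagents that add atoms: none
Why: fluoride cleavage of the silyl ether is buffered so that the freed C8 alkoxide neither adds to the methylene lactone nor translactonises.

**Step 20**
Reactants: 31 (E)-2-methylbut-2-en-1-ol (tiglyl alcohol)
Product: 32 [(2R,3R)-2,3-dimethyloxiran-2-yl]methanol
Conditions: Ti(OiPr)4 (cat.), D-(−)-diethyl tartrate, t-BuOOH, 4 Å MS, CH2Cl2, −20 °C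
Reagents that add atoms: tert-butyl hydroperoxide, CC(C)(C)OO
Why: Sharpless asymmetric epoxidation with the D-(−)-tartrate catalyst sets both oxirane centres (2R,3R), and syn addition keeps the two methyl groups cis.

**Step 21**
Reactants: 32 [(2R,3R)-2,3-dimethyloxiran-2-yl]methanol
Product: 33 (2S,3R)-2,3-dimethyloxirane-2-carboxylic acid
Conditions: RuCl3·xH2O (cat.), NaIO4, MeCN/CCl4/H2O, rt
Reagents that add atoms: water, O
Why: RuO4 oxidation of the primary alcohol through the aldehyde hydrate gives the acid with the oxirane intact (the change of the C2 label from R to S is a CIP effect).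

**Step 22**
Reactants: 30 the C8 alcohol; 33 the epoxy acid
Product: 35 (1R,2Z,4Z,6R,7R,8R,10R)-1,10-epoxygermacra-2,4,11(13)-trien-12,6-olid-8-yl (2S,3R)-2,3-dimethyloxirane-2-carboxylate (CNP0122107.1), via mixed anhydride 34 (not isolated)
Conditions: 33, 2,4,6-Cl3C6H2COCl, Et3N, PhMe, rt; then 30, DMAP, PhMe, rt
Reagents that add atoms: none
Why: Yamaguchi esterification, in which DMAP attacks the aliphatic carbonyl of the mixed anhydride (the aroyl carbonyl is shielded by its ortho chlorines) and the acylpyridinium acylates the C8 hydroxyl with retention at all centres.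

**Compound list**

1 | (S)-glycidol | OC[C@H]1CO1 | starting material
2 | (R)-2-{[(4-methoxybenzyl)oxy]methyl}oxirane | COc1ccc(COC[C@H]2CO2)cc1 | intermediate
3 | (R)-1-[(4-methoxybenzyl)oxy]pent-4-yn-2-ol | C#CC[C@@H](O)COCc1ccc(OC)cc1 | intermediate
4 | (R)-tert-butyl({1-[(4-methoxybenzyl)oxy]pent-4-yn-2-yl}oxy)dimethylsilane | C#CC[C@@H](O[Si](C)(C)C(C)(C)C)COCc1ccc(OC)cc1 | intermediate
5 | dimethyl[(1E,4R)-4-(TBSO)-5-(PMBO)-2-methylpent-1-en-1-yl]alane | C[Al](C)/C=C(C)/C[C@@H](O[Si](C)(C)C(C)(C)C)COCc1ccc(OC)cc1 | intermediate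
6 | lithium butyl(dimethyl)[(1E,4R)-4-(TBSO)-5-(PMBO)-2-methylpent-1-en-1-yl]aluminate | [Li+].CCCC[Al-](C)(C)/C=C(C)/C[C@@H](O[Si](C)(C)C(C)(C)C)COCc1ccc(OC)cc1 | intermediate
7 | (2E,5R)-5-[(tert-butyldimethylsilyl)oxy]-6-[(4-methoxybenzyl)oxy]-3-methylhex-2-en-1-ol | OC/C=C(C)/C[C@@H](O[Si](C)(C)C(C)(C)C)COCc1ccc(OC)cc1 | intermediate
8 | {(2R,3R)-3-[(2R)-2-(TBSO)-3-(PMBO)propyl]-3-methyloxiran-2-yl}methanol | OC[C@H]1O[C@]1(C)C[C@@H](O[Si](C)(C)C(C)(C)C)COCc2ccc(OC)cc2 | intermediate
9 | (2S,3R)-3-[(2R)-2-(TBSO)-3-(PMBO)propyl]-3-methyloxirane-2-carbaldehyde | O=C[C@H]1O[C@]1(C)C[C@@H](O[Si](C)(C)C(C)(C)C)COCc2ccc(OC)cc2 | intermediate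
10 | (2R,3R)-2-[(2R)-2-(TBSO)-3-(PMBO)propyl]-2-methyl-3-vinyloxirane | C=C[C@H]1O[C@]1(C)C[C@@H](O[Si](C)(C)C(C)(C)C)COCc2ccc(OC)cc2 | intermediate
11 | (2R)-2-[(tert-butyldimethylsilyl)oxy]-3-[(2R,3R)-2-methyl-3-vinyloxiran-2-yl]propan-1-ol | C=C[C@H]1O[C@]1(C)C[C@@H](O[Si](C)(C)C(C)(C)C)CO | intermediate
12 | (2R)-2-[(tert-butyldimethylsilyl)oxy]-3-[(2R,3R)-2-methyl-3-vinyloxiran-2-yl]propanal | C=C[C@H]1O[C@]1(C)C[C@@H](O[Si](C)(C)C(C)(C)C)C=O | intermediate
13 | 2-{(1E,3R)-3-(TBSO)-4-[(2R,3R)-2-methyl-3-vinyloxiran-2-yl]but-1-en-1-yl}-4,4,5,5-tetramethyl-1,3,2-dioxaborolane | C=C[C@H]1O[C@]1(C)C[C@@H](O[Si](C)(C)C(C)(C)C)/C=C/B2OC(C)(C)C(C)(C)O2 | intermediate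
14 | acenaphthenequinone | O=C1C(=O)c2cccc3cccc1c23 | starting material
15 | (1R,2S)-1,2-dimethyl-1,2-dihydroacenaphthylene-1,2-diol (mac diol) | O[C@]1(C)c2cccc3cccc(c23)[C@]1(C)O | intermediate
16 | {(1E,3R)-3-(TBSO)-4-[(2R,3R)-2-methyl-3-vinyloxiran-2-yl]but-1-en-1-yl}boronic acid | C=C[C@H]1O[C@]1(C)C[C@@H](O[Si](C)(C)C(C)(C)C)/C=C/B(O)O | intermediate
17 | B(mac) ester of boronic acid 16 | C=C[C@H]1O[C@]1(C)C[C@@H](O[Si](C)(C)C(C)(C)C)/C=C/B2O[C@]3(C)c4cccc5cccc(c45)[C@]3(C)O2 | intermediate
18 | propargyl alcohol | C#CCO | starting material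
19 | 4-methyl-2,5-dihydro-1,2-oxamagnesole (chelated Z-alkenylmagnesium alkoxide) | CC1=C[Mg]OC1 | intermediate
20 | (Z)-3-iodo-2-methylprop-2-en-1-ol | I/C=C(C)\CO | intermediate
21 | (Z)-3-iodo-2-methylprop-2-enal | I/C=C(C)\C=O | intermediate
22 | (Z)-1-iodo-2-methylbuta-1,3-diene | I/C=C(C)\C=C | intermediate
23 | methyl 2-bromoacrylate | C=C(Br)C(=O)OC | starting material
24 | [(1Z)-2-methylbuta-1,3-dien-1-yl]lithium | [Li]/C=C(C)\C=C | intermediate
25 | lithium (mac)[(1E,3R)-alkenyl][(1Z)-2-methylbuta-1,3-dien-1-yl]borate (mixture at boron) | [Li+].C=C[C@H]1O[C@]1(C)C[C@@H](O[Si](C)(C)C(C)(C)C)/C=C/[B-]2(/C=C(C)\C=C)O[C@]3(C)c4cccc5cccc(c45)[C@]3(C)O2 | intermediate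
26 | methyl (3R,4R,5Z)-3-{(1R)-1-(TBSO)-2-[(2R,3R)-2-methyl-3-vinyloxiran-2-yl]ethyl}-6-methyl-2-methylidene-4-[B(mac)]octa-5,7-dienoate | C=C(C(=O)OC)[C@@H]([C@@H](/C=C(C)\C=C)B1O[C@]2(C)c3cccc4cccc(c34)[C@]2(C)O1)[C@H](O[Si](C)(C)C(C)(C)C)C[C@@]5(C)O[C@@H]5C=C | intermediate
27 | methyl (3S,4R,5Z)-3-{(1R)-1-(TBSO)-2-[(2R,3R)-2-methyl-3-vinyloxiran-2-yl]ethyl}-4-hydroxy-6-methyl-2-methylideneocta-5,7-dienoate | C=C(C(=O)OC)[C@@H]([C@@H](/C=C(C)\C=C)O)[C@H](O[Si](C)(C)C(C)(C)C)C[C@@]1(C)O[C@@H]1C=C | intermediate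
28 | (4S,5R)-4-{(1R)-1-(TBSO)-2-[(2R,3R)-2-methyl-3-vinyloxiran-2-yl]ethyl}-3-methylidene-5-[(1Z)-2-methylbuta-1,3-dien-1-yl]oxolan-2-one | C=C1C(=O)O[C@H](/C=C(C)\C=C)[C@H]1[C@H](O[Si](C)(C)C(C)(C)C)C[C@@]2(C)O[C@@H]2C=C | intermediate
29 | (1R,2Z,4Z,6R,7S,8R,10R)-8-[(tert-butyldimethylsilyl)oxy]-1,10-epoxygermacra-2,4,11(13)-trien-12,6-olide | C=C1C(=O)O[C@@H]2/C=C(C)\C=C/[C@H]3O[C@]3(C)C[C@@H](O[Si](C)(C)C(C)(C)C)[C@@H]12 | intermediate
30 | (1R,2Z,4Z,6R,7R,8R,10R)-1,10-epoxy-8-hydroxygermacra-2,4,11(13)-trien-12,6-olide | C=C1C(=O)O[C@@H]2/C=C(C)\C=C/[C@H]3O[C@]3(C)C[C@@H](O)[C@@H]12 | intermediate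
31 | (E)-2-methylbut-2-en-1-ol (tiglyl alcohol) | C/C=C(\C)CO | starting material
32 | [(2R,3R)-2,3-dimethyloxiran-2-yl]methanol | OC[C@@]1(C)O[C@@H]1C | intermediate
33 | (2S,3R)-2,3-dimethyloxirane-2-carboxylic acid | OC(=O)[C@@]1(C)O[C@@H]1C | intermediate
34 | (2S,3R)-2,3-dimethyloxirane-2-carboxylic 2,4,6-trichlorobenzoic anhydride | O=C(OC(=O)[C@@]1(C)O[C@@H]1C)c1c(Cl)cc(Cl)cc1Cl | intermediate
35 | (1R,2Z,4Z,6R,7R,8R,10R)-1,10-epoxygermacra-2,4,11(13)-trien-12,6-olid-8-yl (2S,3R)-2,3-dimethyloxirane-2-carboxylate (CNP0122107.1) | C=C1C(=O)O[C@@H]2/C=C(C)\C=C/[C@H]3O[C@]3(C)C[C@@H](OC(=O)[C@@]3(C)O[C@@H]3C)[C@@H]12 | target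

**Step count**

Total: 22 steps. Longest linear sequence: 16 steps (steps 1–10, 12, 16–19, 22).

**Steps most likely to fail**

Step 16 (conjunctive coupling). What may go wrong: direct transfer of either alkenyl group to palladium (Suzuki coupling), the dienyl group acting as acceptor through its terminal vinyl group (vinylogous shift through a π-allyl), ionisation of the vinyl oxirane by Pd(0), or poor facial selectivity. The fallback sets out from 12 and returns at 27; it forms C6–C7 by a thermal allylboration through a closed chair transition state, with C7–C11 already present in the reagent. Aldehyde 12 would be homologated with the Ohira–Bestmann reagent (K2CO3, MeOH) to the terminal alkyne F1, which would be carboxylated (LiHMDS, ClCO2Me, −78 °C) to the ynoate F2. Conjugate syn hydroalumination (DIBAL-H, HMPA, cat. MeCu, THF) and trapping of the α-metallated acrylate with ICH2Bpin should give the 2-(methoxycarbonyl)allylboronate F3 with the C8 chain trans to CH2B. Commercial (Z)-3-methylpent-2-en-4-yn-1-ol would be semi-hydrogenated (Lindlar catalyst, quinoline) to the dienol F4 and oxidised (MnO2) to the Z-dienal F5. Heating F3 with F5 in toluene should give the anti C6/C7 adduct through the chair transition state (E-crotyl analogue) and, after work-up, hydroxy ester 27, which is lactonised to 28 as in step 17. The facial sense relative to C8 would rest on the allylic silyl ether of F3.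

Step 18 (ring-closing metathesis). What may go wrong: oligomerisation in place of closure of the strained ten-membered ring, or attack of the alkylidene formed on the oxirane vinyl group at the internal C4=C5 bond (ring contraction with loss of isoprene). The fallback sets out from 21 and returns at 29; it is a relay ring-closing metathesis, in which the catalyst is loaded at a remote terminal olefin and delivered to C3, so that only the oxirane vinyl group is left as partner. Iodoenal 21 would be olefinated with hex-5-enylidenetriphenylphosphorane (hex-5-enyltriphenylphosphonium bromide, KHMDS) to the relay iodotriene F6. F6 would replace 22 in step 16 to give the relay boronate F7, and step 17 would give the relay lactone F8. With the ruthenium carbene, F8 should first expel cyclopentene and then close C2=C3 to give 29.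

Step 22 (acylation of C8–OH). What may go wrong: slow acylation of the hindered C8 hydroxyl by the α-quaternary acid, so that base-induced translactonisation to the 8,12-lactone or conjugate addition to the methylene lactone takes over. The fallback sets out from 28 and returns at 35; the acyl group is put on before the ten-membered ring crowds C8. Lactone 28 would be desilylated (TBAF/AcOH) to the seco alcohol F9 and esterified with 33 under the Yamaguchi conditions to the seco ester F10. Ring-closing metathesis of F10 as in step 18 should then give 35 directly.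

**Further compounds**

F1 | step 16 | tert-butyldimethyl({(2R)-1-[(2R,3R)-2-methyl-3-vinyloxiran-2-yl]but-3-yn-2-yl}oxy)silane | C=C[C@H]1O[C@]1(C)C[C@@H](O[Si](C)(C)C(C)(C)C)C#C
F2 | step 16 | methyl (4R)-4-[(tert-butyldimethylsilyl)oxy]-5-[(2R,3R)-2-methyl-3-vinyloxiran-2-yl]pent-2-ynoate | C=C[C@H]1O[C@]1(C)C[C@@H](O[Si](C)(C)C(C)(C)C)C#CC(=O)OC
F3 | step 16 | methyl (2Z,4R)-4-[(tert-butyldimethylsilyl)oxy]-5-[(2R,3R)-2-methyl-3-vinyloxiran-2-yl]-2-[(4,4,5,5-tetramethyl-1,3,2-dioxaborolan-2-yl)methyl]pent-2-enoate | C=C[C@H]1O[C@]1(C)C[C@@H](O[Si](C)(C)C(C)(C)C)/C=C(/CB2OC(C)(C)C(C)(C)O2)C(=O)OC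
F4 | step 16 | (2Z)-3-methylpenta-2,4-dien-1-ol | OC/C=C(C)\C=C
F5 | step 16 | (2Z)-3-methylpenta-2,4-dienal | O=C/C=C(C)\C=C
F6 | step 18 | (1Z,3Z)-1-iodo-2-methylnona-1,3,8-triene | I/C=C(C)\C=C/CCCC=C
F7 | step 18 | methyl (3R,4R,5Z,7Z)-3-{(1R)-1-(TBSO)-2-[(2R,3R)-2-methyl-3-vinyloxiran-2-yl]ethyl}-6-methyl-2-methylidene-4-[B(mac)]trideca-5,7,12-trienoate | C=C(C(=O)OC)[C@@H]([C@@H](/C=C(C)\C=C/CCCC=C)B1O[C@]2(C)c3cccc4cccc(c34)[C@]2(C)O1)[C@H](O[Si](C)(C)C(C)(C)C)C[C@@]5(C)O[C@@H]5C=C
F8 | step 18 | (4S,5R)-4-{(1R)-1-(TBSO)-2-[(2R,3R)-2-methyl-3-vinyloxiran-2-yl]ethyl}-3-methylidene-5-[(1Z,3Z)-2-methylnona-1,3,8-trien-1-yl]oxolan-2-one | C=C1C(=O)O[C@H](/C=C(C)\C=C/CCCC=C)[C@H]1[C@H](O[Si](C)(C)C(C)(C)C)C[C@@]2(C)O[C@@H]2C=C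
F9 | step 22 | (4R,5R)-4-{(1R)-1-hydroxy-2-[(2R,3R)-2-methyl-3-vinyloxiran-2-yl]ethyl}-3-methylidene-5-[(1Z)-2-methylbuta-1,3-dien-1-yl]oxolan-2-one | C=C1C(=O)O[C@H](/C=C(C)\C=C)[C@H]1[C@H](O)C[C@@]2(C)O[C@@H]2C=C
F10 | step 22 | (1R)-1-{(3R,4R... as F9}-derived ester: (1R)-1-[(2R,3R)-2-[(1Z)-2-methylbuta-1,3-dien-1-yl]-4-methylidene-5-oxooxolan-3-yl]-2-[(2R,3R)-2-methyl-3-vinyloxiran-2-yl]ethyl (2S,3R)-2,3-dimethyloxirane-2-carboxylate | C=C1C(=O)O[C@H](/C=C(C)\C=C)[C@H]1[C@H](OC(=O)[C@@]3(C)O[C@@H]3C)C[C@@]2(C)O[C@@H]2C=C
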